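Free monomer that is lost reappears as monomer in chains: at the last noon reading the two add up to 100% of the charge. One number per flask therefore tells how far it has gone, the fraction f of free monomer left. Its burn is b = −ln f. The loss is pseudo-first-order in free monomer, with a rate constant k per chain. If chains begin at a steady rate c, their number is ct and b is 0.5 k c t squared. Noon allows this: monomer in chains grows 2.57-fold from 40.0 s to 60.0 s, where t squared gives 2.25, and the burn at the last reading is 0.0769.

| flask | free monomer | pre-initiator | remark | time |
|---|---|---|---|---|
| noon | 1.2 M | 1.5 mol% | run made earlier |  |
| winter | 0.40 M | 1.5 mol% | run made earlier |  |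
| south-east | 0.80 M | 1.5 mol% |  | 5.0 min |
| south-west | 0.80 M | 0.4 mol% |  | 5.0 min |

- noon (time / s: monomer in chains / %, free monomer / %): 12.0: 0, 99.7; 25.0: 0.3, 98.7; 40.0: 3.0, 98.3; 50.0: 5.7, 95.3; 60.0: 7.7, 92.6
- winter (time / s: monomer in chains / %, free monomer / %): 12.0: 0.9, 100.3; 25.0: 0, 99.9; 40.0: 0, 100.9; 50.0: 0, 99.5; 60.0: 1.0, 99.5

(standard deviation of a reading: 0.5 percentage points)

* which of the two ends with the longer chains by the average number of monomer units in a chain (chains begun, living or dead) ("neither" if they lie within 10%) (south-east / south-west / neither)
* average number of monomer units in a chain (chains begun, living or dead) at the end, south-east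
* average number of monomer units in a chain (chains begun, living or dead) at the end, south-west

Taking c proportional to [free monomer] times [pre-initiator], an assumption for the loading because both runs hold it equal, south-east's 11.1 is its dose, the charged [free monomer] times [pre-initiator] times t squared, in units of the noon flask at its last reading. Winter's dose of 0.111 gives a burn of 0.00854, and its last reading of monomer in chains is 1.0%.

Dividing monomer in chains by ct gives length = 0.5 k [free monomer] t (1 − f)/b. The runs show no chain count, so k stays unread and ratios are what can be reckoned.

Time raises the length directly and lowers (1 − f)/b through the dose, but both flasks run 5.0 min. Free monomer enters the length once and the dose twice, but both hold 0.80 M. Pre-initiator cancels from the front of the formula and acts through the dose, and here the flasks differ. South-east reckons to f = 42.6%. South-west, with dose 2.96, reckons to 79.6%. The length ratio, south-west over south-east, is then 1.33, which clears the margin of 10%, so south-west should end longer.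

The forecast also names south-west, with 100 and 190 units, a ratio of 1.90 against 1.33 here: “South-west has longer chains under any plausible ki.”

The flasks give 193 units for south-east and 275 for south-west, a ratio of 1.42.

    free monomer + initiator → living end + monomer in chains (k = 0.00454 M⁻¹ s⁻¹)
    free monomer + living end → monomer in chains + living end, rate k2*[living end]*[free monomer] (k = 3.08 M⁻¹ s⁻¹)
    pre-initiator ⇌ initiator (K = 4.09, k = 0.00955 s⁻¹)

South-east keeps 18% of its free monomer and south-west 58%, less than reckoned in both. Scaling south-east's own burn by dose, a flask like south-west but with 1.6 mol% has dose 11.9 and should keep 15.9%. That flask keeps 16.2% and ends at 189 units.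

The runs stem from a simulated flask with constants of no real substance; scatter was added.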